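**Retrosynthetic overview**
- Target ⇐ its tris-MOM ether ⇐ cis-(3S,4S)-isoflavan-4-ol: C3 is fixed by dynamic kinetic resolution during transfer hydrogenation, then the carbinol is re-oxidised.
- That alcohol ⇐ MOM-protected 2-hydroxydeoxybenzoin bearing an aryl 1,1-dimethylpropargyl ether: one flask closes ring C (C2 from DMF-DMA, O1–C2 bond), then ring D (propargyl Claisen, 1,5-H shift, oxa-6π), then reduces in situ.
- Deoxybenzoin ⇐ Houben–Hoesch C-acylation of phloroglucinol (ring A) with an arylacetonitrile (C4–C4a bond).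
- Arylacetonitrile ⇐ 3,4-dihydroxybenzaldehyde (ring B) by 4-O-selective propargylation and one-carbon reductive cyanation.
- Ring order: A and B purchased; C then D in the same operation; stereocentre last.

Assumption: the stereocentre in the SMILES is C3 with S configuration, and a sequence run in one flask without isolation is counted as one step.

**Step 1**
Reactants: 1 3,4-dihydroxybenzaldehyde; 2 3-chloro-3-methylbut-1-yne
Product: 3 3-hydroxy-4-[(2-methylbut-3-yn-2-yl)oxy]benzaldehyde
Conditions: DBU (1.2 equiv), CuCl2·2H2O (0.2 mol%), MeCN, −5 to 0 °C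
Reagents that add atoms: none
Why: The 4-OH (para to the formyl group, pKa about 7) is deprotonated selectively by DBU and its phenoxide captures the copper-bound propargylic electrophile from 2 (copper-catalysed propargylic etherification), leaving the much less acidic 3-OH free.

**Step 2**
Reactants: 3 3-hydroxy-4-[(2-methylbut-3-yn-2-yl)oxy]benzaldehyde
Product: 5 {3-hydroxy-4-[(2-methylbut-3-yn-2-yl)oxy]phenyl}acetonitrile, via N-vinylformamide 4 (not isolated)
Conditions: TosMIC (1.2 equiv), t-BuOK (3.2 equiv), DME, −35 °C to rt; then MeOH, 65 °C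
Reagents that add atoms: p-toluenesulfonylmethyl isocyanide (TosMIC), Cc1ccc(cc1)S(=O)(=O)C[N+]#[C-]
Why: Van Leusen reductive cyanation: the TosMIC anion adds to the aldehyde, the oxazoline opens to the N-vinylformamide, and methanolysis with loss of sulfinate gives the homologated nitrile under basic conditions that the tertiary propargylic ether (no propargylic hydrogen) tolerates.

**Step 3**
Reactants: 5 {3-hydroxy-4-[(2-methylbut-3-yn-2-yl)oxy]phenyl}acetonitrile; 6 phloroglucinol (benzene-1,3,5-triol)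
Product: 8 2-{3-hydroxy-4-[(2-methylbut-3-yn-2-yl)oxy]phenyl}-1-(2,4,6-trihydroxyphenyl)ethan-1-one, via ketiminium chloride 7 (not isolated)
Conditions: HCl (g), Et2O, 0 °C, 24 h; then H2O, 80 °C
Reagents that add atoms: water, O
Why: Houben–Hoesch reaction: symmetric, highly nucleophilic phloroglucinol attacks the HCl-activated nitrile to give a single mono-acylation product after hydrolysis, and the tertiary propargylic ether is expected to survive because the alkynyl group destabilises the cation needed for its cleavage.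

**Step 4**
Reactants: 8 2-{3-hydroxy-4-[(2-methylbut-3-yn-2-yl)oxy]phenyl}-1-(2,4,6-trihydroxyphenyl)ethan-1-one
Product: 9 1-[2-hydroxy-4,6-bis(methoxymethoxy)phenyl]-2-{3-(methoxymethoxy)-4-[(2-methylbut-3-yn-2-yl)oxy]phenyl}ethan-1-one
Conditions: MOMCl (3.3 equiv), i-Pr2NEt (4 equiv), CH2Cl2, 0 °C to rt
Reagents that add atoms: chloromethyl methyl ether (MOMCl), COCCl
Why: MOM ether formation on the three ordinary phenols, while the ortho-hydroxyl hydrogen-bonded to the ketone is far less nucleophilic and stays free, as in the standard bis-MOM protection of phloroacetophenone.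

**Step 5**
Reactants: 9 1-[2-hydroxy-4,6-bis(methoxymethoxy)phenyl]-2-{3-(methoxymethoxy)-4-[(2-methylbut-3-yn-2-yl)oxy]phenyl}ethan-1-one
Product: 14 (3S,4S)-5,7-bis(methoxymethoxy)-3-[8-(methoxymethoxy)-2,2-dimethyl-2H-chromen-6-yl]-3,4-dihydro-2H-chromen-4-ol, via enaminone 10 (not isolated), via isoflavone propargyl ether 11 (not isolated), via pyranoisoflavone 12 (not isolated), via racemic isoflavanone 13 (not isolated)
Conditions: Me2NCH(OMe)2 (2 equiv), DMF, 90 °C, 2 h, then 140 °C, 6 h; cool, add RuCl(p-cymene)[(S,S)-TsDPEN] (3 mol%), HCO2H–Et3N (1:1, 6 equiv), 40 °C, same flask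
Reagents that add atoms: N,N-dimethylformamide dimethyl acetal (DMF-DMA), COC(OC)N(C)C
Why: Proposed new method: three individually known events are run consecutively in one flask, namely DMF-DMA aminomethylenation of the 2-hydroxydeoxybenzoin with addition–elimination closure of ring C, aryl propargyl ether Claisen rearrangement to the only free ortho carbon followed by 1,5-H shift and oxa-6π electrocyclisation to ring D, then Noyori–Ikariya transfer hydrogenation in which the chromone C=C is reduced, the isoflavanone racemises at C3 through its enol under Et3N, and the (S,S)-catalyst delivers hydride to C4 in the sense known for chroman-4-one (4S) from the face opposite the C3 aryl group of the faster-reacting 3S ketone to give the cis (3S,4S) alcohol by dynamic kinetic resolution; the closest known reactions are the DMF-DMA isoflavone synthesis, the thermal chromene synthesis from aryl 1,1-dimethylpropargyl ethers and the transfer hydrogenation of isoflavones to cis-isoflavan-4-ols.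

**Step 6**
Reactants: 14 (3S,4S)-5,7-bis(methoxymethoxy)-3-[8-(methoxymethoxy)-2,2-dimethyl-2H-chromen-6-yl]-3,4-dihydro-2H-chromen-4-ol
Product: 15 (3S)-5,7-bis(methoxymethoxy)-3-[8-(methoxymethoxy)-2,2-dimethyl-2H-chromen-6-yl]-2,3-dihydro-4H-chromen-4-one
Conditions: Dess–Martin periodinane (1.3 equiv), pyridine (4 equiv), CH2Cl2, 0 °C
Reagents that add atoms: none
Why: Dess–Martin oxidation of the benzylic alcohol under pyridine buffer is fast at 0 °C and does not pass through the enol, so the C4 stereocentre is erased while C3 stays S.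

**Step 7**
Reactants: 15 (3S)-5,7-bis(methoxymethoxy)-3-[8-(methoxymethoxy)-2,2-dimethyl-2H-chromen-6-yl]-2,3-dihydro-4H-chromen-4-one
Product: 16 (3S)-5,7-dihydroxy-3-(8-hydroxy-2,2-dimethyl-2H-chromen-6-yl)-2,3-dihydro-4H-chromen-4-one
Conditions: ZnBr2 (3 equiv), n-PrSH (6 equiv), CH2Cl2, 0 °C, 15 min
Reagents that add atoms: none
Why: Lewis acid/thiol cleavage of phenolic MOM ethers (the oxocarbenium ion is captured by the thiol) is complete in minutes at 0 °C in an aprotic medium, which limits enolisation at C3 and protonation of the chromene.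

**Compound list**
1 | 3,4-dihydroxybenzaldehyde | O=Cc1ccc(O)c(O)c1 | starting material
2 | 3-chloro-3-methylbut-1-yne | CC(C)(Cl)C#C | starting material
3 | 3-hydroxy-4-[(2-methylbut-3-yn-2-yl)oxy]benzaldehyde | O=Cc1ccc(OC(C)(C)C#C)c(O)c1 | intermediate
4 | N-[2-{3-hydroxy-4-[(2-methylbut-3-yn-2-yl)oxy]phenyl}-1-(4-methylbenzenesulfonyl)ethenyl]formamide | O=CNC(=Cc1ccc(OC(C)(C)C#C)c(O)c1)S(=O)(=O)c1ccc(C)cc1 | intermediate
5 | {3-hydroxy-4-[(2-methylbut-3-yn-2-yl)oxy]phenyl}acetonitrile | N#CCc1ccc(OC(C)(C)C#C)c(O)c1 | intermediate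
6 | phloroglucinol (benzene-1,3,5-triol) | Oc1cc(O)cc(O)c1 | starting material
7 | 2-{3-hydroxy-4-[(2-methylbut-3-yn-2-yl)oxy]phenyl}-1-(2,4,6-trihydroxyphenyl)ethan-1-iminium chloride | [Cl-].[NH2+]=C(Cc1ccc(OC(C)(C)C#C)c(O)c1)c1c(O)cc(O)cc1O | intermediate
8 | 2-{3-hydroxy-4-[(2-methylbut-3-yn-2-yl)oxy]phenyl}-1-(2,4,6-trihydroxyphenyl)ethan-1-one | O=C(Cc1ccc(OC(C)(C)C#C)c(O)c1)c1c(O)cc(O)cc1O | intermediate
9 | 1-[2-hydroxy-4,6-bis(methoxymethoxy)phenyl]-2-{3-(methoxymethoxy)-4-[(2-methylbut-3-yn-2-yl)oxy]phenyl}ethan-1-one | COCOc1cc(O)c(C(=O)Cc2ccc(OC(C)(C)C#C)c(OCOC)c2)c(OCOC)c1 | intermediate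
10 | 3-(dimethylamino)-1-[2-hydroxy-4,6-bis(methoxymethoxy)phenyl]-2-{3-(methoxymethoxy)-4-[(2-methylbut-3-yn-2-yl)oxy]phenyl}prop-2-en-1-one | CN(C)C=C(C(=O)c1c(O)cc(OCOC)cc1OCOC)c1ccc(OC(C)(C)C#C)c(OCOC)c1 | intermediate
11 | 5,7-bis(methoxymethoxy)-3-{3-(methoxymethoxy)-4-[(2-methylbut-3-yn-2-yl)oxy]phenyl}-4H-chromen-4-one | C#CC(C)(C)Oc1ccc(cc1OCOC)-c1coc2cc(OCOC)cc(OCOC)c2c1=O | intermediate
12 | 5,7-bis(methoxymethoxy)-3-[8-(methoxymethoxy)-2,2-dimethyl-2H-chromen-6-yl]-4H-chromen-4-one | CC1(C)C=Cc2cc(cc(OCOC)c2O1)-c1coc2cc(OCOC)cc(OCOC)c2c1=O | intermediate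
13 | rac-5,7-bis(methoxymethoxy)-3-[8-(methoxymethoxy)-2,2-dimethyl-2H-chromen-6-yl]-2,3-dihydro-4H-chromen-4-one | CC1(C)C=Cc2cc(cc(OCOC)c2O1)C1COc2cc(OCOC)cc(OCOC)c2C1=O | intermediate
14 | (3S,4S)-5,7-bis(methoxymethoxy)-3-[8-(methoxymethoxy)-2,2-dimethyl-2H-chromen-6-yl]-3,4-dihydro-2H-chromen-4-ol (3-H and 4-H cis) | CC1(C)C=Cc2cc([C@H]3COc4cc(OCOC)cc(OCOC)c4[C@H]3O)cc(OCOC)c2O1 | intermediate
15 | (3S)-5,7-bis(methoxymethoxy)-3-[8-(methoxymethoxy)-2,2-dimethyl-2H-chromen-6-yl]-2,3-dihydro-4H-chromen-4-one | CC1(C)C=Cc2cc([C@H]3COc4cc(OCOC)cc(OCOC)c4C3=O)cc(OCOC)c2O1 | intermediate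
16 | (3S)-5,7-dihydroxy-3-(8-hydroxy-2,2-dimethyl-2H-chromen-6-yl)-2,3-dihydro-4H-chromen-4-one | CC1(C)C=Cc2cc([C@H]3COc4cc(O)cc(O)c4C3=O)cc(O)c2O1 | target

**Totals and risks**
Total step count: 7. Longest linear sequence: 7 (1 to 16; 2 and 6 enter at steps 1 and 3).

The step most likely to fail is step 5. An incomplete Claisen stage would leave a terminal alkyne that can poison the ruthenium catalyst, the electron-rich chromanone carbonyl may be reduced slowly, and the 2,4,6-trioxygenated benzylic alcohol can ionise. The fallback sets out from 9 and comes back at 15. The flask is worked up after the heating stage and 12 is isolated. 12 is reduced 1,4 with LiBH(s-Bu)3 (THF, −78 °C) and the enolate is trapped with Me3SiCl to give the silyl enol ether 5,7-bis(methoxymethoxy)-3-[8-(methoxymethoxy)-2,2-dimethyl-2H-chromen-6-yl]-4-(trimethylsilyloxy)-2H-chromene F6. Catalytic enantioselective protonation of F6 (BINOL-derived N-triflyl thiophosphoramide, phenol as proton source, toluene) then gives 15 directly, so that 14 and step 6 are not needed. The catalyst antipode that gives 3S would have to be fixed on a test scale.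

The second is step 3, where HCl may cleave the tertiary propargylic ether or add to the alkyne. The fallback sets out from 1 and comes back at 9, and brings in the propargyl group only after the acid step. 1 is benzylated at the 4-OH (BnBr, NaHCO3, NaI, DMF) to 4-(benzyloxy)-3-hydroxybenzaldehyde F1. TosMIC/t-BuOK then MeOH gives [4-(benzyloxy)-3-hydroxyphenyl]acetonitrile F2. Hoesch reaction with 6 gives 2-[4-(benzyloxy)-3-hydroxyphenyl]-1-(2,4,6-trihydroxyphenyl)ethan-1-one F3. MOMCl/i-Pr2NEt gives 2-[4-(benzyloxy)-3-(methoxymethoxy)phenyl]-1-[2-hydroxy-4,6-bis(methoxymethoxy)phenyl]ethan-1-one F4. Hydrogenolysis (H2, Pd/C, EtOAc) frees 2-[4-hydroxy-3-(methoxymethoxy)phenyl]-1-[2-hydroxy-4,6-bis(methoxymethoxy)phenyl]ethan-1-one F5. Its only non-chelated phenol is then etherified with 2 (DBU, CuCl2·2H2O, MeCN, 0 °C) to give 9.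

The third is step 7, where C3 may epimerise through the enol and the chromene is acid-sensitive. The fallback sets out from 12 (isolated by stopping step 5 after the heating stage) and comes back at 16. It removes the protecting groups before the stereocentre exists. 12 is deprotected at the achiral isoflavone stage (HCl, MeOH, 40 °C) to 5,7-dihydroxy-3-(8-hydroxy-2,2-dimethyl-2H-chromen-6-yl)-4H-chromen-4-one F7. C3 is then set last by rhodium-catalysed asymmetric hydrogenation of the chromone C2=C3 bond ([Rh(cod)2]BF4 with a chiral bisphosphine–thiourea ligand, H2, i-PrOH). The carbonyl hydrogen-bonds to the ligand, and the undirected chromene alkene should be left alone. This last reaction is itself unprecedented on this substrate, and the ligand antipode would be chosen by screening.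

**Further compounds**
F1 | step 3 | 4-(benzyloxy)-3-hydroxybenzaldehyde | O=Cc1ccc(OCc2ccccc2)c(O)c1
F2 | step 3 | [4-(benzyloxy)-3-hydroxyphenyl]acetonitrile | N#CCc1ccc(OCc2ccccc2)c(O)c1
F3 | step 3 | 2-[4-(benzyloxy)-3-hydroxyphenyl]-1-(2,4,6-trihydroxyphenyl)ethan-1-one | O=C(Cc1ccc(OCc2ccccc2)c(O)c1)c1c(O)cc(O)cc1O
F4 | step 3 | 2-[4-(benzyloxy)-3-(methoxymethoxy)phenyl]-1-[2-hydroxy-4,6-bis(methoxymethoxy)phenyl]ethan-1-one | COCOc1cc(O)c(C(=O)Cc2ccc(OCc3ccccc3)c(OCOC)c2)c(OCOC)c1
F5 | step 3 | 2-[4-hydroxy-3-(methoxymethoxy)phenyl]-1-[2-hydroxy-4,6-bis(methoxymethoxy)phenyl]ethan-1-one | COCOc1cc(O)c(C(=O)Cc2ccc(O)c(OCOC)c2)c(OCOC)c1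
F6 | step 5 | 5,7-bis(methoxymethoxy)-3-[8-(methoxymethoxy)-2,2-dimethyl-2H-chromen-6-yl]-4-(trimethylsilyloxy)-2H-chromene | CC1(C)C=Cc2cc(cc(OCOC)c2O1)C1=C(O[Si](C)(C)C)c2c(OCOC)cc(OCOC)cc2OC1
F7 | step 7 | 5,7-dihydroxy-3-(8-hydroxy-2,2-dimethyl-2H-chromen-6-yl)-4H-chromen-4-one | CC1(C)C=Cc2cc(cc(O)c2O1)-c1coc2cc(O)cc(O)c2c1=O
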